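**Plan**

1. Retrosynthesis (germacranolide numbering): remove the C15 silyl ether, the 1,10-epoxide (from the E-C1=C10 alkene) and the C8 methacrylate, open the 6,12-lactone to a C6/C12 diol, then cut the ring bond C5–C6.
2. C5 is the vinylic CH of the Z-C4=C5 alkene of the ten-membered ring and C6 is the allylic ring carbon that carries the lactone oxygen. C5–C6 is therefore the bond an alkenyl–metal makes with an aldehyde, and the cis C4=C5 and E-C1=C10 alkenes fold the seco chain for closure.
3. Chain cuts: C4–C15 and C5–I (anti-carbomagnesiation of a C4≡C5 alkyne), C3–C4 (alkynylation), C1–C2 and C10–C14 (carboalumination/oxirane), C9–C10 (acetylide alkylation), C7–C11 (epoxide opening).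
4. Forward: C6–C9 epoxy alcohol, C7 branch, chain growth to C5, ten-membered carbocycle by C5–C6 closure, then γ-lactone by oxidative lactonization, then methacrylate, oxirane last.
5. Stereochemistry: C7/C8 from Sharpless epoxidation and invertive opening; C3 from catalytic asymmetric alkynylation; E-C1=C10 from syn-carboalumination; Z-C4=C5 from a magnesium chelate; C6 from Felkin/1,3-anti addition in the ring closure; C1/C10 from peripheral epoxidation.

Key step: step 16

Remark: germacrane numbers (C1–C10 ring, C11–C13 lactone carbons, C14 ring methyl, C15 hydroxymethyl) serve as locants for all intermediates. It is assumed that peracid attacks the E-C1=C10 alkene of the ten-membered ring from its outer face, as is usual for germacra-1(10),4-dienolides.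

**Step 1**
Reactants: 1 (E)-but-2-ene-1,4-diol
Product: 2 (E)-4-hydroxybut-2-en-1-yl pivalate
Conditions: PivCl (1 equiv), pyridine, CH2Cl2, −20 °C, diol in excess
Reagents that add atoms: pivaloyl chloride CC(C)(C)C(=O)Cl
Why: Statistical monoacylation of a symmetric diol; the pivalate resists acyl migration and later deactivates C8 toward nucleophiles.

**Step 2**
Reactants: 2 (E)-4-hydroxybut-2-en-1-yl pivalate
Product: 3 (2R,3R)-epoxy alcohol (C6–C9 unit)
Conditions: Ti(OiPr)4 (0.1 equiv), D-(−)-diethyl tartrate (0.12 equiv), tBuOOH, 4 Å molecular sieves, CH2Cl2, −20 °C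
Reagents that add atoms: tert-butyl hydroperoxide CC(C)(C)OO
Why: Sharpless asymmetric epoxidation; D-(−)-tartrate should give the (2R,3R)-trans-epoxide, which fixes C8 and, after inversion, C7.

**Step 3**
Reactants: 4 2,3-dibromoprop-1-ene
Product: 5 2-bromoallyl 4-methoxybenzyl ether
Conditions: 4-methoxybenzyl alcohol, NaH, THF, 0 °C to rt
Reagents that add atoms: (4-methoxyphenyl)methanol COc1ccc(CO)cc1
Why: Williamson ether synthesis by SN2 at the allylic bromide; the vinylic bromide does not react.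

**Step 4**
Reactants: 3 (2R,3R)-epoxy alcohol; 5 2-bromoallyl 4-methoxybenzyl ether
Product: 8 anti C6/C8-diol pivalate, via alkenyllithium 6 (not isolated), via alkenylmagnesium bromide 7 (not isolated)
Conditions: 5 (3 equiv), tBuLi (6 equiv), Et2O, −78 °C; MgBr2·OEt2, −78 °C; CuI (0.3 equiv), then 3, THF, −45 to −20 °C; aq. NH4Cl
Reagents that add atoms: none
Why: Copper-catalysed SN2 opening of a 2,3-epoxy alcohol by an alkenyl Grignard reagent at C7 (attack at C8 is disfavoured by the adjacent acyloxymethyl group) with inversion, so that C7 and C8 end anti; low temperature holds back β-elimination of 7.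

**Step 5**
Reactants: 8 anti C6/C8-diol pivalate
Product: 9 C6,C8-bis(triethylsilyl) ether
Conditions: Et3SiOTf (2.5 equiv), 2,6-lutidine, CH2Cl2, −78 to 0 °C
Reagents that add atoms: triethylsilyl trifluoromethanesulfonate CC[Si](CC)(CC)OS(=O)(=O)C(F)(F)F
Why: Silylation of both hydroxyls with a silyl triflate; the primary and the secondary silyl ether can later be removed at different times.

**Step 6**
Reactants: 9 C6,C8-bis(triethylsilyl) ether
Product: 10 C9 primary alcohol
Conditions: iBu2AlH (2.2 equiv), CH2Cl2, −78 °C; aq. potassium sodium tartrate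
Reagents that add atoms: none
Why: Reductive cleavage of the pivalate by a hydride reagent at low temperature leaves silyl and PMB ethers intact.

**Step 7**
Reactants: 10 C9 primary alcohol
Product: 13 terminal alkyne (C10≡C1), via triflate 11 (not isolated), via trimethylsilyl alkyne 12 (not isolated)
Conditions: Tf2O, 2,6-lutidine, CH2Cl2, −78 °C; LiC≡CSiMe3 (from ethynyltrimethylsilane and nBuLi), THF/DMPU, −78 to −20 °C; K2CO3, MeOH, rt
Reagents that add atoms: ethynyltrimethylsilane C#C[Si](C)(C)C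
Why: SN2 alkylation of a lithium acetylide with a primary triflate at −78 °C (the low temperature suppresses participation of the neighbouring silyl ether), followed by methanolysis of the alkynylsilane.

**Step 8**
Reactants: 13 terminal alkyne
Product: 16 (E)-homoallylic alcohol (C3–OH), via alkenylalane 14 (not isolated), via lithium alanate 15 (not isolated)
Conditions: Me3Al (3 equiv), Cp2ZrCl2 (0.3 equiv), CH2Cl2, 0 °C to rt; nBuLi, THF, −78 °C; oxirane, −30 °C to rt; aq. potassium sodium tartrate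
Reagents that add atoms: trimethylaluminium C[Al](C)C; oxirane C1CO1
Why: Negishi zirconium-catalysed carboalumination adds methyl (to C10) and aluminium (to C1) syn across the alkyne and so fixes the E-C1=C10 geometry; the alanate then opens oxirane to add C2 and C3.

**Step 9**
Reactants: 16 (E)-homoallylic alcohol
Product: 17 C3 aldehyde
Conditions: Dess–Martin periodinane, NaHCO3, CH2Cl2, 0 °C; used crude
Reagents that add atoms: none
Why: Dess–Martin oxidation under buffered conditions should give the β,γ-unsaturated aldehyde without migration of the alkene.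

**Step 10**
Reactants: 17 C3 aldehyde
Product: 19 (3S)-propargylic alcohol, via silylated alkynol 18 (not isolated)
Conditions: ethynyltrimethylsilane (3 equiv), Me2Zn (3 equiv), ProPhenol ligand (0.1 equiv; the enantiomer that delivers the alkynyl group to the Re face of the aldehyde), Ph3P=O (0.2 equiv), toluene, 0 °C; then K2CO3, MeOH, rt
Reagents that add atoms: ethynyltrimethylsilane C#C[Si](C)(C)C
Why: Zinc–ProPhenol-catalysed enantioselective alkynylation of an aldehyde; the alkynylzinc adds to the Re face and sets (3S) under amine-free conditions that spare the enolizable aldehyde, and methanolysis frees the terminal alkyne.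

**Step 11**
Reactants: 19 (3S)-propargylic alcohol
Product: 22 (Z)-alkenyl iodide C3,C15-diol, via magnesium chelate 20 (not isolated), via iodo silane 21 (not isolated)
Conditions: (iPrO)Me2SiCH2MgCl (3.5 equiv), CuI (0.2 equiv), THF, 0 °C to rt; I2, THF, −78 °C; crude product: H2O2 (30%), KHCO3, THF/MeOH, rt to 40 °C
Reagents that add atoms: [(isopropoxy)dimethylsilyl]methylmagnesium chloride CC(C)O[Si](C)(C)C[Mg]Cl; iodine II; hydrogen peroxide OO
Why: Copper-catalysed anti-carbomagnesiation of a propargylic alcohol puts the silylmethyl group on C4 and magnesium on C5 inside a five-membered magnesium alkoxide chelate, so iodine ends cis to C3 (the later Z-C4=C5 geometry); Tamao oxidation then converts the C–Si bond into the C15 hydroxyl.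

**Step 12**
Reactants: 22 (Z)-alkenyl iodide C3,C15-diol
Product: 23 C15 tert-butyldiphenylsilyl ether
Conditions: tBuPh2SiCl (1.1 equiv), imidazole, CH2Cl2, 0 °C
Reagents that add atoms: tert-butyl(chloro)diphenylsilane CC(C)(C)[Si](Cl)(c1ccccc1)c1ccccc1
Why: Selective silylation of the primary allylic hydroxyl over the hindered secondary one.

**Step 13**
Reactants: 23 C15 silyl ether
Product: 24 C3 acetate
Conditions: Ac2O, pyridine, DMAP (0.1 equiv), CH2Cl2, 0 °C to rt
Reagents that add atoms: acetic anhydride CC(=O)OC(C)=O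
Why: DMAP-catalysed acetylation of the remaining secondary allylic hydroxyl.

**Step 14**
Reactants: 24 C3 acetate
Product: 25 C6 primary alcohol
Conditions: PPTS (0.2 equiv), MeOH/CH2Cl2, 0 °C
Reagents that add atoms: none
Why: Acid-catalysed methanolysis should remove the primary triethylsilyl ether faster than the secondary one and the tert-butyldiphenylsilyl ether.

**Step 15**
Reactants: 25 C6 primary alcohol
Product: 26 C6 aldehyde with (Z)-alkenyl iodide
Conditions: Dess–Martin periodinane, NaHCO3, CH2Cl2, 0 °C; used at once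
Reagents that add atoms: none
Why: Dess–Martin oxidation with NaHCO3 as buffer and no amine base should give the α-branched β-silyloxy aldehyde without epimerization at C7 or elimination.

**Step 16**
Reactants: 26 C6 aldehyde with (Z)-alkenyl iodide
Product: 28 ten-membered (6R)-allylic alcohol, via alkenylchromium dichloride 27 (not isolated)
Conditions: CrCl2 (15 equiv), NiCl2 (0.15 equiv), degassed DMSO, 0.002 M, rt, slow addition of 26
Reagents that add atoms: none
Why: CrCl2 reduces NiCl2 to zerovalent nickel, which inserts into the C5–I bond with retention of geometry; transmetalation gives the alkenyl trivalent chromium species 27, whose C5 adds to the C6 aldehyde (intramolecular Nozaki–Hiyama–Kishi reaction, closest precedent: macrocyclizations of alkenyl iodide aldehydes to medium carbocycles). The ten-membered carbocycle closes by 1,2-addition of C5 to the carbonyl (10-exo-trig at C6) under high dilution. The new C6 centre should form by attack on the Re face, which the Felkin–Anh model (C7–C8 bond anti to the incoming C5) and 1,3-anti induction from the C8 silyloxy group both predict; the two effects reinforce because C7 and C8 are anti. The step needs chemoselectivity for the C–I bond (acetate, silyl ethers, PMB ether and the other alkenes are inert to CrCl2) and ring closure over oligomerization, which the cis C4=C5 and E-C1=C10 alkenes favour by folding C5 toward C6. No base is present, so the aldehyde should keep its C7 configuration.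

**Step 17**
Reactants: 28 ten-membered (6R)-allylic alcohol
Product: 29 C6,C12-diol
Conditions: DDQ (1.3 equiv), CH2Cl2/pH 7 buffer, 0 °C
Reagents that add atoms: none
Why: Oxidative cleavage of the PMB ether by DDQ; silyl ethers, acetate and the alkenes should survive.

**Step 18**
Reactants: 29 C6,C12-diol
Product: 32 trans-fused α-methylene γ-lactone, via hydroxy enal 30 (not isolated), via lactol 31 (not isolated)
Conditions: TEMPO (0.3 equiv), PhI(OAc)2 (3 equiv), CH2Cl2, rt
Reagents that add atoms: none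
Why: TEMPO-catalysed oxidative lactonization of a 2-methylene-1,4-diol: the primary allylic alcohol is oxidized first, the C6 hydroxyl closes the lactol, and the lactol is oxidized to the lactone; the trans fusion follows from C6 and C7.

**Step 19**
Reactants: 32 trans-fused α-methylene γ-lactone
Product: 33 C8 alcohol
Conditions: camphorsulfonic acid (0.2 equiv), MeOH/CH2Cl2, 0 °C to rt
Reagents that add atoms: none
Why: Acid-catalysed methanolysis of the secondary triethylsilyl ether; the primary tert-butyldiphenylsilyl ether should survive.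

**Step 20**
Reactants: 33 C8 alcohol
Product: 34 C8 methacrylate
Conditions: methacrylic anhydride (3 equiv), Et3N, DMAP (0.3 equiv), CH2Cl2, rt
Reagents that add atoms: methacrylic anhydride C=C(C)C(=O)OC(=O)C(C)=C
Why: DMAP-catalysed acylation of the only free hydroxyl with an anhydride.

**Step 21**
Reactants: 34 C8 methacrylate
Product: 35 (1R,10R)-epoxide
Conditions: mCPBA (1.05 equiv), NaHCO3, CH2Cl2, −20 to 0 °C
Reagents that add atoms: 3-chloroperbenzoic acid OOC(=O)c1cccc(Cl)c1
Why: Prilezhaev epoxidation; the electron-rich C1=C10 alkene should react before the C4=C5 alkene (three allylic oxygens) and the two enoates, and attack on the outer face of the E-alkene in the ten-membered ring should give the trans (1R,10R)-epoxide.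

**Step 22**
Reactants: 35 (1R,10R)-epoxide
Product: 36 CNP0319155.1
Conditions: HF·pyridine, pyridine, THF, 0 °C to rt
Reagents that add atoms: none
Why: Fluoride cleavage of the silyl ether under buffered conditions that should leave the epoxide, both esters and the α-methylene lactone intact.

**Compound list**

1 | (E)-but-2-ene-1,4-diol | OC/C=C/CO | starting material
2 | (E)-4-hydroxybut-2-en-1-yl 2,2-dimethylpropanoate | CC(C)(C)C(=O)OC/C=C/CO | intermediate
3 | [(2R,3R)-3-(hydroxymethyl)oxiran-2-yl]methyl 2,2-dimethylpropanoate | OC[C@H]1O[C@@H]1COC(=O)C(C)(C)C | intermediate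
4 | 2,3-dibromoprop-1-ene | C=C(Br)CBr | starting material
5 | 1-{[(2-bromoprop-2-en-1-yl)oxy]methyl}-4-methoxybenzene | C=C(Br)COCc1ccc(OC)cc1 | intermediate
6 | {3-[(4-methoxybenzyl)oxy]prop-1-en-2-yl}lithium | [Li]C(=C)COCc1ccc(OC)cc1 | intermediate
7 | {3-[(4-methoxybenzyl)oxy]prop-1-en-2-yl}magnesium bromide | Br[Mg]C(=C)COCc1ccc(OC)cc1 | intermediate
8 | (2S,3S)-2-hydroxy-3-(hydroxymethyl)-4-{[(4-methoxybenzyl)oxy]methyl}pent-4-en-1-yl 2,2-dimethylpropanoate (C6,C8-diol; C7 and C8 anti) | OC[C@H](C(=C)COCc1ccc(OC)cc1)[C@H](O)COC(=O)C(C)(C)C | intermediate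
9 | (2S,3S)-4-{[(4-methoxybenzyl)oxy]methyl}-2-[(triethylsilyl)oxy]-3-{[(triethylsilyl)oxy]methyl}pent-4-en-1-yl 2,2-dimethylpropanoate | CC[Si](CC)(CC)OC[C@H](C(=C)COCc1ccc(OC)cc1)[C@H](O[Si](CC)(CC)CC)COC(=O)C(C)(C)C | intermediate
10 | (2S,3S)-4-{[(4-methoxybenzyl)oxy]methyl}-2-[(triethylsilyl)oxy]-3-{[(triethylsilyl)oxy]methyl}pent-4-en-1-ol | CC[Si](CC)(CC)OC[C@H](C(=C)COCc1ccc(OC)cc1)[C@H](O[Si](CC)(CC)CC)CO | intermediate
11 | trifluoromethanesulfonate of 10 (C9–OTf) | CC[Si](CC)(CC)OC[C@H](C(=C)COCc1ccc(OC)cc1)[C@H](O[Si](CC)(CC)CC)COS(=O)(=O)C(F)(F)F | intermediate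
12 | 7-(trimethylsilyl) derivative of 13 | CC[Si](CC)(CC)OC[C@H](C(=C)COCc1ccc(OC)cc1)[C@H](O[Si](CC)(CC)CC)CC#C[Si](C)(C)C | intermediate
13 | 2-{[(4-methoxybenzyl)oxy]methyl}-4-[(triethylsilyl)oxy]-3-{[(triethylsilyl)oxy]methyl}hept-1-en-6-yne (C7, C8 as in 8) | CC[Si](CC)(CC)OC[C@H](C(=C)COCc1ccc(OC)cc1)[C@H](O[Si](CC)(CC)CC)CC#C | intermediate
14 | (E)-alkenyl(dimethyl)alane from 13 (methyl on C10, aluminium on C1, trans to C9) | CC[Si](CC)(CC)OC[C@H](C(=C)COCc1ccc(OC)cc1)[C@H](O[Si](CC)(CC)CC)C/C(C)=C/[Al](C)C | intermediate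
15 | lithium butyl(dimethyl)alkenylalanate from 14 | CC[Si](CC)(CC)OC[C@H](C(=C)COCc1ccc(OC)cc1)[C@H](O[Si](CC)(CC)CC)C/C(C)=C/[Al-](C)(C)CCCC.[Li+] | intermediate
16 | (3E)-8-{[(4-methoxybenzyl)oxy]methyl}-4-methyl-6-[(triethylsilyl)oxy]-7-{[(triethylsilyl)oxy]methyl}nona-3,8-dien-1-ol (C7, C8 as in 8) | CC[Si](CC)(CC)OC[C@H](C(=C)COCc1ccc(OC)cc1)[C@H](O[Si](CC)(CC)CC)C/C(C)=C/CCO | intermediate
17 | corresponding (3E)-nona-3,8-dienal (aldehyde at C3) | CC[Si](CC)(CC)OC[C@H](C(=C)COCc1ccc(OC)cc1)[C@H](O[Si](CC)(CC)CC)C/C(C)=C/CC=O | intermediate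
18 | (3S,5E)-10-{[(4-methoxybenzyl)oxy]methyl}-6-methyl-8-[(triethylsilyl)oxy]-9-{[(triethylsilyl)oxy]methyl}-1-(trimethylsilyl)undeca-5,10-dien-1-yn-3-ol | CC[Si](CC)(CC)OC[C@H](C(=C)COCc1ccc(OC)cc1)[C@H](O[Si](CC)(CC)CC)C/C(C)=C/C[C@H](O)C#C[Si](C)(C)C | intermediate
19 | (3S,5E)-10-{[(4-methoxybenzyl)oxy]methyl}-6-methyl-8-[(triethylsilyl)oxy]-9-{[(triethylsilyl)oxy]methyl}undeca-5,10-dien-1-yn-3-ol | CC[Si](CC)(CC)OC[C@H](C(=C)COCc1ccc(OC)cc1)[C@H](O[Si](CC)(CC)CC)C/C(C)=C/C[C@H](O)C#C | intermediate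
20 | cyclic magnesium alkoxide (ring O3–Mg–C5=C4–C3; C4 bears CH2SiMe2OiPr) | CC[Si](CC)(CC)OC[C@H](C(=C)COCc1ccc(OC)cc1)[C@H](O[Si](CC)(CC)CC)C/C(C)=C/C[C@@H]1O[Mg]C=C1C[Si](C)(C)OC(C)C | intermediate
21 | (3S)-alkenyl iodide with CH2SiMe2(OiPr) on C4, iodine on C5 cis to C3 | CC[Si](CC)(CC)OC[C@H](C(=C)COCc1ccc(OC)cc1)[C@H](O[Si](CC)(CC)CC)C/C(C)=C/C[C@H](O)/C(C[Si](C)(C)OC(C)C)=C\I | intermediate
22 | (2Z,3S,5E)-2-(iodomethylidene)-10-{[(4-methoxybenzyl)oxy]methyl}-6-methyl-8-[(triethylsilyl)oxy]-9-{[(triethylsilyl)oxy]methyl}undeca-5,10-diene-1,3-diol | CC[Si](CC)(CC)OC[C@H](C(=C)COCc1ccc(OC)cc1)[C@H](O[Si](CC)(CC)CC)C/C(C)=C/C[C@H](O)/C(CO)=C\I | intermediate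
23 | 1-O-(tert-butyldiphenylsilyl) ether of 22 (C15–OSi) | CC[Si](CC)(CC)OC[C@H](C(=C)COCc1ccc(OC)cc1)[C@H](O[Si](CC)(CC)CC)C/C(C)=C/C[C@H](O)/C(CO[Si](c1ccccc1)(c1ccccc1)C(C)(C)C)=C\I | intermediate
24 | 3-O-acetate of 23 | CC[Si](CC)(CC)OC[C@H](C(=C)COCc1ccc(OC)cc1)[C@H](O[Si](CC)(CC)CC)C/C(C)=C/C[C@H](OC(C)=O)/C(CO[Si](c1ccccc1)(c1ccccc1)C(C)(C)C)=C\I | intermediate
25 | C6 primary alcohol from 24 (C8–OSiEt3 kept) | OC[C@H](C(=C)COCc1ccc(OC)cc1)[C@H](O[Si](CC)(CC)CC)C/C(C)=C/C[C@H](OC(C)=O)/C(CO[Si](c1ccccc1)(c1ccccc1)C(C)(C)C)=C\I | intermediate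
26 | C6 aldehyde from 25 (seco aldehyde with (Z)-alkenyl iodide) | O=C[C@H](C(=C)COCc1ccc(OC)cc1)[C@H](O[Si](CC)(CC)CC)C/C(C)=C/C[C@H](OC(C)=O)/C(CO[Si](c1ccccc1)(c1ccccc1)C(C)(C)C)=C\I | intermediate
27 | alkenylchromium dichloride from 26 (Cr on C5 in place of I) | O=C[C@H](C(=C)COCc1ccc(OC)cc1)[C@H](O[Si](CC)(CC)CC)C/C(C)=C/C[C@H](OC(C)=O)/C(CO[Si](c1ccccc1)(c1ccccc1)C(C)(C)C)=C\[Cr](Cl)Cl | intermediate
28 | (3S,6R)-3-acetoxy-15-(tert-butyldiphenylsilyloxy)-12-(4-methoxybenzyloxy)-8-(triethylsilyloxy)germacra-1(10)E,4Z,11(13)-trien-6-ol (C7, C8 as in 8) | CC[Si](CC)(CC)O[C@@H]1C/C(C)=C/C[C@H](OC(C)=O)/C(CO[Si](c2ccccc2)(c2ccccc2)C(C)(C)C)=C\[C@@H](O)[C@@H]1C(=C)COCc1ccc(OC)cc1 | intermediate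
29 | C6,C12-diol from 28 | CC[Si](CC)(CC)O[C@@H]1C/C(C)=C/C[C@H](OC(C)=O)/C(CO[Si](c2ccccc2)(c2ccccc2)C(C)(C)C)=C\[C@@H](O)[C@@H]1C(=C)CO | intermediate
30 | 6-hydroxy 12-aldehyde (enal) from 29 | CC[Si](CC)(CC)O[C@@H]1C/C(C)=C/C[C@H](OC(C)=O)/C(CO[Si](c2ccccc2)(c2ccccc2)C(C)(C)C)=C\[C@@H](O)[C@@H]1C(=C)C=O | intermediate
31 | 6,12-lactol (trans-fused, C12 epimers) | CC[Si](CC)(CC)O[C@@H]1C/C(C)=C/C[C@H](OC(C)=O)/C(CO[Si](c3ccccc3)(c3ccccc3)C(C)(C)C)=C\[C@H]2OC(O)C(=C)[C@@H]21 | intermediate
32 | 3-acetoxy-15-(tert-butyldiphenylsilyloxy)-8-(triethylsilyloxy)germacra-1(10)E,4Z,11(13)-trien-12,6-olide | CC[Si](CC)(CC)O[C@@H]1C/C(C)=C/C[C@H](OC(C)=O)/C(CO[Si](c3ccccc3)(c3ccccc3)C(C)(C)C)=C\[C@H]2OC(=O)C(=C)[C@@H]21 | intermediate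
33 | 8-hydroxy lactone from 32 | O[C@@H]1C/C(C)=C/C[C@H](OC(C)=O)/C(CO[Si](c3ccccc3)(c3ccccc3)C(C)(C)C)=C\[C@H]2OC(=O)C(=C)[C@@H]21 | intermediate
34 | 8-methacrylate of 33 | C=C(C)C(=O)O[C@@H]1C/C(C)=C/C[C@H](OC(C)=O)/C(CO[Si](c3ccccc3)(c3ccccc3)C(C)(C)C)=C\[C@H]2OC(=O)C(=C)[C@@H]21 | intermediate
35 | (1R,10R)-1,10-epoxide of 34 (15-O-silyl ether of the target) | C=C(C)C(=O)O[C@@H]1C[C@@]2(C)O[C@@H]2C[C@H](OC(C)=O)/C(CO[Si](c3ccccc3)(c3ccccc3)C(C)(C)C)=C\[C@H]2OC(=O)C(=C)[C@@H]21 | intermediate
36 | CNP0319155.1, (1R,3S,4Z,6R,7R,8R,10R)-3-acetoxy-1,10-epoxy-15-hydroxy-8-(methacryloyloxy)germacra-4,11(13)-dien-12,6-olide | C=C(C)C(=O)O[C@@H]1C[C@@]2(C)O[C@@H]2C[C@H](OC(C)=O)/C(CO)=C\[C@H]2OC(=O)C(=C)[C@@H]21 | target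

**Totals**

Total step count: 22. Longest linear sequence: 21 steps (steps 1, 2 and 4–22; step 3 prepares the side reagent 5).

**Steps most likely to fail**

Step 16. Intermolecular coupling may compete with closure of the strained ten-membered ring, and the alkenylchromium may add to the wrong aldehyde face. The fallback corrects the C6 configuration after the ring is closed. It sets out from 28 as obtained in a mixture with its C6 epimer. Dess–Martin oxidation of the mixture gives the macrocyclic C6 ketone (4-en-6-one) F1, which is used without delay. Corey–Bakshi–Shibata reduction (BH3·SMe2, oxazaborolidine antipode chosen for hydride delivery to the Si face, −40 °C) then returns to 28.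

Step 11. The functionalized Grignard reagent may add sluggishly or with loss of regiocontrol, and the allylsilane may be attacked by iodine during the quench. The fallback sets out from 18, isolated by omitting the methanolysis of step 10. Syn-hydrostannation (Bu3SnH, PdCl2(PPh3)2, THF) places tin on C4 and leaves silicon cis to C3, giving the 4-stannyl-5-silyl alkenyl alcohol F2. Tin–lithium exchange on the lithium alkoxide (MeLi, THF, −78 °C) and trapping with paraformaldehyde gives the C3,C15-diol alkenylsilane F3. Iododesilylation with N-iodosuccinimide (MeCN/ClCH2CN, 0 °C, retention) returns to 22.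

Step 21. The ring conformer that reacts may expose the wrong face of the C1=C10 alkene, which would give the (1S,10S)-epoxide. The fallback replaces substrate control by reagent control. It sets out from 34 and uses a Shi epoxidation (fructose-derived ketone of the enantiomeric series matched to the required face, KHSO5, K2CO3 buffer, MeCN/dimethoxymethane, 0 °C), in which the chiral dioxirane selects the conformer and face. It comes back at 35 and makes no new compound (F0).

**Further compounds**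

F1 | step 16 | macrocyclic C6 ketone: 3-acetoxy-15-(tert-butyldiphenylsilyloxy)-12-(4-methoxybenzyloxy)-8-(triethylsilyloxy)germacra-1(10)E,4Z,11(13)-trien-6-one | CC[Si](CC)(CC)O[C@@H]1C/C(C)=C/C[C@H](OC(C)=O)/C(CO[Si](c2ccccc2)(c2ccccc2)C(C)(C)C)=C\C(=O)[C@@H]1C(=C)COCc1ccc(OC)cc1
F2 | step 11 | 4-(tributylstannyl)-5-(trimethylsilyl) alkenyl alcohol from 18 (silicon cis to C3) | CC[Si](CC)(CC)OC[C@H](C(=C)COCc1ccc(OC)cc1)[C@H](O[Si](CC)(CC)CC)C/C(C)=C/C[C@H](O)/C([Sn](CCCC)(CCCC)CCCC)=C\[Si](C)(C)C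
F3 | step 11 | C3,C15-diol alkenylsilane (trimethylsilyl on C5 cis to C3) | CC[Si](CC)(CC)OC[C@H](C(=C)COCc1ccc(OC)cc1)[C@H](O[Si](CC)(CC)CC)C/C(C)=C/C[C@H](O)/C(CO)=C\[Si](C)(C)C
F0 | step 21 | none | none
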